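**Retrosynthetic overview**
- Target atom labels: C1 (C–OH), C2 (aryl), O3, C4, C5 (H), C6 (aryl), O7, C8; ring A = C1/C5/C6/O7/C8, ring B = C1/C2/O3/C4/C5.
- Ring B is closed last through the O3–C4 ether bond (C–O bond formation at a primary carbon); this is the step that locks the trans ring fusion.
- The C1–O and C2–O bonds come from a hydroxyl-directed syn-dihydroxylation of an E-benzylidene oxolane-methanol (ring A already present).
- Ring A is formed first as a γ-lactone by an enantioselective Stobbe-type aldol–lactonisation (sets C5 and C6), then reduced to the oxolane.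
- The aldol donor comes from a Heck reaction of 4-bromoveratrole with dimethyl itaconate.

Assumption: the SMILES is read literally as (1S,2S,5S,6R), which puts 1-OH and 5-H on opposite faces (a trans-fused 3,7-dioxabicyclo[3.3.0]octane, not the cis-fused gmelinol frame); the route targets exactly this isomer.

**Route**

Step 1
Reactants: 1 4-bromo-1,2-dimethoxybenzene; 2 dimethyl itaconate
Product: 3 dimethyl (2E)-2-[(3,4-dimethoxyphenyl)methylidene]butanedioate
Conditions: Pd(OAc)2 (2 mol%), P(o-tol)3 (4 mol%), NaOAc, DMF, 110 °C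
Reagents that add atoms: none
Why: Mizoroki–Heck reaction in which aryl–palladium adds to the CH2 terminus of itaconate and syn β-hydride elimination of the benzylic hydrogen gives the aryl-conjugated E-alkene (aryl trans to the attached ester); no stereocentre is formed.

Step 2
Reactants: 3 dimethyl (2E)-2-[(3,4-dimethoxyphenyl)methylidene]butanedioate; 4 3,4-dimethoxybenzaldehyde
Product: 6 methyl (2R,3R,4E)-2-(3,4-dimethoxyphenyl)-4-[(3,4-dimethoxyphenyl)methylidene]-5-oxooxolane-3-carboxylate, via aldol adduct 5 (not isolated)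
Conditions: bifunctional iminophosphorane–thiourea organocatalyst (tert-leucine-derived, P(4-MeOC6H4)3=N unit, 10 mol%, antipode chosen to give 2R), 4 Å MS, toluene, −20 °C
Reagents that add atoms: none
Why: Proposed new method: a catalytic enantioselective Stobbe-type aldol–lactonisation, in which the iminophosphorane superbase reversibly deprotonates the CH2 of 3 (α to an ester and allylic to the styrene, estimated pKa about 19–20 in DMSO), the thiourea binds 4 and directs C–C bond formation to one aldehyde face (sets C2), the aldolate is removed from the aldol/retro-aldol equilibrium by irreversible 5-exo-trig acyl transfer onto the neighbouring conjugated ester (the expelled methoxide is protonated by the catalyst, so the base turns over), and the still acidic C3–H equilibrates to the 2,3-trans lactone; the closest known reaction types are the stoichiometric, racemic Stobbe condensation stopped at the paraconic lactone and iminophosphorane-catalysed direct aldol additions of comparably weak carbon acids.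

Step 3
Reactants: 6 methyl (2R,3R,4E)-2-(3,4-dimethoxyphenyl)-4-[(3,4-dimethoxyphenyl)methylidene]-5-oxooxolane-3-carboxylate
Product: 7 (3E,4S,5R)-5-(3,4-dimethoxyphenyl)-3-[(3,4-dimethoxyphenyl)methylidene]-4-(hydroxymethyl)oxolan-2-ol
Conditions: i-Bu2AlH (4.5 equiv), CH2Cl2, −78 → −50 °C; aq. KNaC4H4O6 work-up
Reagents that add atoms: none
Why: DIBAL-H reduction in which the lactone stops at the cyclic lactol aluminate at low temperature while the saturated methyl ester goes to the primary alcohol, hydride adding 1,2 so that the E-alkene and both stereocentres are untouched (the lactol is an anomer mixture).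

Step 4
Reactants: 7 (3E,4S,5R)-5-(3,4-dimethoxyphenyl)-3-[(3,4-dimethoxyphenyl)methylidene]-4-(hydroxymethyl)oxolan-2-ol
Product: 8 [(2R,3S,4E)-2-(3,4-dimethoxyphenyl)-4-[(3,4-dimethoxyphenyl)methylidene]oxolan-3-yl]methanol
Conditions: Et3SiH, BF3·OEt2, CH2Cl2, −78 → −40 °C
Reagents that add atoms: none
Why: ionic hydrogenation of a lactol (Kraus lactol-to-ether reduction), in which BF3 ionises the anomeric OH to the allylic oxocarbenium ion and Et3SiH delivers hydride to the carbon next to oxygen; no stereocentre is made or changed and the alkene geometry is kept.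

Step 5
Reactants: 8 [(2R,3S,4E)-2-(3,4-dimethoxyphenyl)-4-[(3,4-dimethoxyphenyl)methylidene]oxolan-3-yl]methanol
Product: 10 (3S,4S,5R)-5-(3,4-dimethoxyphenyl)-3-[(S)-(3,4-dimethoxyphenyl)(hydroxy)methyl]-4-(hydroxymethyl)oxolan-3-ol, via osmate ester 9 (not isolated)
Conditions: OsO4 (1.05 equiv), TMEDA (1.1 equiv), CH2Cl2, −78 °C; then aq. Na2SO3, THF, rt → 40 °C
Reagents that add atoms: osmium tetroxide O=[Os](=O)(=O)=O
Why: Donohoe hydrogen-bond-directed dihydroxylation, in which the OsO4·TMEDA complex is held by the homoallylic OH and adds suprafacially ([3+2]) to the alkene face syn to CH2OH, placing the tertiary OH cis to CH2OH (the relationship that becomes the trans ring fusion) and, because the alkene is E, giving the S benzylic carbinol.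

Step 6
Reactants: 10 (3S,4S,5R)-5-(3,4-dimethoxyphenyl)-3-[(S)-(3,4-dimethoxyphenyl)(hydroxy)methyl]-4-(hydroxymethyl)oxolan-3-ol
Product: 12 (1S,2S,5S,6R)-2,6-bis(3,4-dimethoxyphenyl)-3,7-dioxabicyclo[3.3.0]octan-1-ol, via primary tosylate 11 (not isolated)
Conditions: TsCl (1.05 equiv), Et3N, Me3N·HCl (cat.), CH2Cl2, 0 °C; then NaH, THF, 0 → 40 °C
Reagents that add atoms: none
Why: chemoselective sulfonylation of the primary alcohol followed by an intramolecular Williamson etherification (5-exo-tet) in which the benzylic alkoxide displaces the primary tosylate; no stereocentre is touched, so the trans fusion and all four configurations are inherited from 10, and the competing 4-exo closure by the tertiary alkoxide should be much slower.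

**Compound list**

1 | 4-bromo-1,2-dimethoxybenzene | COc1ccc(Br)cc1OC | starting material
2 | dimethyl itaconate | COC(=O)CC(=C)C(=O)OC | starting material
3 | dimethyl (2E)-2-[(3,4-dimethoxyphenyl)methylidene]butanedioate | COC(=O)C/C(=C\c1ccc(OC)c(OC)c1)C(=O)OC | intermediate
4 | 3,4-dimethoxybenzaldehyde | COc1ccc(C=O)cc1OC | starting material
5 | dimethyl (2E,3R)-2-[(3,4-dimethoxyphenyl)methylidene]-3-[(R)-(3,4-dimethoxyphenyl)(hydroxy)methyl]butanedioate (aldol adduct) | COC(=O)[C@@H]([C@@H](O)c1ccc(OC)c(OC)c1)/C(=C\c1ccc(OC)c(OC)c1)C(=O)OC | intermediate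
6 | methyl (2R,3R,4E)-2-(3,4-dimethoxyphenyl)-4-[(3,4-dimethoxyphenyl)methylidene]-5-oxooxolane-3-carboxylate | COc1ccc([C@@H]2OC(=O)/C(=C/c3ccc(OC)c(OC)c3)[C@H]2C(=O)OC)cc1OC | intermediate
7 | (3E,4S,5R)-5-(3,4-dimethoxyphenyl)-3-[(3,4-dimethoxyphenyl)methylidene]-4-(hydroxymethyl)oxolan-2-ol (anomer mixture) | COc1ccc([C@@H]2OC(O)/C(=C/c3ccc(OC)c(OC)c3)[C@H]2CO)cc1OC | intermediate
8 | [(2R,3S,4E)-2-(3,4-dimethoxyphenyl)-4-[(3,4-dimethoxyphenyl)methylidene]oxolan-3-yl]methanol | COc1ccc([C@@H]2OC/C(=C/c3ccc(OC)c(OC)c3)[C@H]2CO)cc1OC | intermediate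
9 | cyclic dioxo-osmium glycolate (hexavalent osmium) of triol 10 through its tertiary and benzylic oxygens, TMEDA adduct | COc1ccc([C@@H]2OC[C@@]3(O[Os](=O)(=O)O[C@H]3c4ccc(OC)c(OC)c4)[C@H]2CO)cc1OC.CN(C)CCN(C)C | intermediate
10 | (3S,4S,5R)-5-(3,4-dimethoxyphenyl)-3-[(S)-(3,4-dimethoxyphenyl)(hydroxy)methyl]-4-(hydroxymethyl)oxolan-3-ol | COc1ccc([C@@H]2OC[C@](O)([C@@H](O)c3ccc(OC)c(OC)c3)[C@H]2CO)cc1OC | intermediate
11 | [(2R,3S,4S)-2-(3,4-dimethoxyphenyl)-4-hydroxy-4-[(S)-(3,4-dimethoxyphenyl)(hydroxy)methyl]oxolan-3-yl]methyl 4-methylbenzenesulfonate | COc1ccc([C@@H]2OC[C@](O)([C@@H](O)c3ccc(OC)c(OC)c3)[C@H]2COS(=O)(=O)c4ccc(C)cc4)cc1OC | intermediate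
12 | (1S,2S,5S,6R)-2,6-bis(3,4-dimethoxyphenyl)-3,7-dioxabicyclo[3.3.0]octan-1-ol | COc1ccc([C@@H]2OC[C@]3(O)[C@H](c4ccc(OC)c(OC)c4)OC[C@@H]23)cc1OC | target

**Step count and risks**

Total step count: 6. Longest linear sequence: 6 steps (1 + 2 → 3 → 6 → 7 → 8 → 10 → 12).

Three steps most likely to fail:

Step 2 (the proposed new reaction). The CH2 of 3 may be too weakly acidic for turnover, the lactone may open by Stobbe-type E1cB elimination, or the ee may be low. The fallback uses known auxiliary chemistry; it sets out from 4 and comes back to the route at 6. Stobbe condensation of 4 with dimethyl succinate (NaOMe, MeOH, reflux) gives (3E)-4-(3,4-dimethoxyphenyl)-3-(methoxycarbonyl)but-3-enoic acid F1. Pivaloyl chloride/Et3N, then lithiated (R)-4-benzyl-1,3-oxazolidin-2-one, gives methyl (2E)-4-[(4R)-4-benzyl-2-oxo-1,3-oxazolidin-3-yl]-2-[(3,4-dimethoxyphenyl)methylidene]-4-oxobutanoate F2. Bu2BOTf, i-Pr2NEt, CH2Cl2, −78 °C, then 4, gives the Evans syn aldol methyl (2E,3R,4R)-3-[(4R)-4-benzyl-2-oxo-1,3-oxazolidine-3-carbonyl]-4-(3,4-dimethoxyphenyl)-2-[(3,4-dimethoxyphenyl)methylidene]-4-hydroxybutanoate F3, the same two centres now set by the auxiliary. MeOMgBr in MeOH/CH2Cl2 at 0 °C replaces the auxiliary by OMe to give 5, which lactonises (cat. PPTS, toluene) to 6.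

Step 5 (directed dihydroxylation). The homoallylic OH may not overcome the steric bias, so osmium would add anti to CH2OH and lead to the cis-fused series. The fallback sets out from 8 and comes back at 10. VO(acac)2 (cat.), t-BuOOH, CH2Cl2, 0 °C epoxidises on the CH2OH face through the vanadate ester to give [(2S,3S,6R,7S)-2,6-bis(3,4-dimethoxyphenyl)-1,5-dioxaspiro[2.4]heptan-7-yl]methanol F4. Kornblum-type oxidative opening at the benzylic carbon (DMSO, Bi(OTf)3 cat., then Et3N) gives (3,4-dimethoxyphenyl)[(3S,4S,5R)-5-(3,4-dimethoxyphenyl)-3-hydroxy-4-(hydroxymethyl)oxolan-3-yl]methanone F5, whose tertiary OH keeps the epoxide configuration. Zn(BH4)2, Et2O, −20 °C reduces the ketone under chelation control, hydride arriving from the ring-CH2 side, to give the S carbinol of 10.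

Step 6 (trans-fused ring closure). Ring strain may slow the 5-exo displacement enough for the tertiary alkoxide to form an oxetane or for the tosylate to decompose. The fallback sets out from 10 and comes back at 12. Tosylate 11 is isolated (TsCl, Et3N, Me3N·HCl, CH2Cl2, 0 °C) and heated with Bu2SnO (toluene, 80 °C) to give the dibutylstannylene acetal of 11 across its tertiary and benzylic oxygens F6. CsF, DMF, 60 °C then alkylates only the tin-activated benzylic oxygen while the tertiary oxygen stays tin-bound, and aqueous work-up releases 12.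

**Further compounds**

F1 | step 2 | (3E)-4-(3,4-dimethoxyphenyl)-3-(methoxycarbonyl)but-3-enoic acid | COC(=O)/C(=C/c1ccc(OC)c(OC)c1)CC(=O)O
F2 | step 2 | methyl (2E)-4-[(4R)-4-benzyl-2-oxo-1,3-oxazolidin-3-yl]-2-[(3,4-dimethoxyphenyl)methylidene]-4-oxobutanoate | COC(=O)/C(=C/c1ccc(OC)c(OC)c1)CC(=O)N1C(=O)OC[C@H]1Cc1ccccc1
F3 | step 2 | methyl (2E,3R,4R)-3-[(4R)-4-benzyl-2-oxo-1,3-oxazolidine-3-carbonyl]-4-(3,4-dimethoxyphenyl)-2-[(3,4-dimethoxyphenyl)methylidene]-4-hydroxybutanoate | COC(=O)/C(=C/c1ccc(OC)c(OC)c1)[C@H]([C@@H](O)c1ccc(OC)c(OC)c1)C(=O)N1C(=O)OC[C@H]1Cc1ccccc1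
F4 | step 5 | [(2S,3S,6R,7S)-2,6-bis(3,4-dimethoxyphenyl)-1,5-dioxaspiro[2.4]heptan-7-yl]methanol | COc1ccc([C@@H]2OC[C@@]3(O[C@H]3c4ccc(OC)c(OC)c4)[C@H]2CO)cc1OC
F5 | step 5 | (3,4-dimethoxyphenyl)[(3S,4S,5R)-5-(3,4-dimethoxyphenyl)-3-hydroxy-4-(hydroxymethyl)oxolan-3-yl]methanone | COc1ccc([C@@H]2OC[C@](O)(C(=O)c3ccc(OC)c(OC)c3)[C@H]2CO)cc1OC
F6 | step 6 | dibutylstannylene acetal of 11 across its tertiary and benzylic oxygens (2,2-dibutyl-1,3,2-dioxastannolane) | COc1ccc([C@@H]2OC[C@@]3(O[Sn](CCCC)(CCCC)O[C@H]3c4ccc(OC)c(OC)c4)[C@H]2COS(=O)(=O)c5ccc(C)cc5)cc1OC
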